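Readings and results were computed for substances that don't exist, noise included.

Each target formed brings one by-product and each target lost takes one along, so c_target equals c_by-product in these flasks. At one temperature, target gains as c_substrate·c_partner and loses as c_target·c_by-product, so it tops where the quotient of those two products reaches a fixed value.

| setting | elm | oak | flask |
|---|---|---|---|
| substrate | 17 mM | 17 mM | 17 mM |
| coupling partner | 4.2 equiv (fed, over 10 h) | 6.6 equiv (fed, over 10 h) | 3.00 equiv (fed, over 10 h) |
| remark | run made earlier | run made earlier |  |
| time |  |  | 40 h |
- elm (time / h: target / %): 6.00: 6; 10.0: 22; 15.0: 30; 25.0: 37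
- oak (time / h: target / %): 6.00: 12; 10.0: 31; 15.0: 40; 25.0: 37

(scatter of a reading: 2 percentage points)
* time up to 40 h at which target stands highest
* the amount of target, in percent of the substrate charged, at that time

Coupling partner in excess makes substrate roughly pseudo-first-order, with the feed counted as half its time. Oak's reading at 10.0 h gives a decay constant of 0.0742 h⁻¹, so this estimate puts about 47.6% of oak's substrate at 15.0 h, where oak read 40%, taken as near its top. That gives 0.0553, the crossing ratio: c_target·c_by-product/(c_substrate·c_partner) where target stops rising.

With less partner, this flask's constant is 0.0337 h⁻¹. At 15.0 h this estimate leaves the flask 71.4% of its substrate, so its forward conversion, 28.6%, stands below the ceiling, the target that the ratio allows, 32.7%. At 25.0 h the estimate leaves 50.9%, so conversion, 49.1%, has passed the ceiling, 26.6%. This reckoning therefore puts the top between those times. The forecast, later, says 37 h and 33%, with target to “flatten, with a broad maximum late in the window”.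

The flask gives 24.6 h and 29.2%.

    substrate + coupling partner ⇌ target + by-product (K = 1.20, k = 0.734 L mol⁻¹ h⁻¹)
    target + by-product → side product (k = 10.7 L mol⁻¹ h⁻¹)

The back reaction makes no difference to the height of the flask's top. A neighbour charged with 5.10 equiv reaches 35.9%, and at 40.0 h its ratio is 0.105, above the crossing ratio of 0.0553 read from oak, with target down to 26.2%.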